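**Retrosynthetic overview**

- Rings: A = catechol ring, B = para-phenylene, C = ring with one OH, D = ortho-phenylene. The 17-membered macrocycle is the only ring made, and it is closed last.
- Target ⇐ O-demethylation (BBr3) ⇐ Raney Ni desulfurisation of a macrocyclic bis(1,3-dithiane), which unveils both CH2–CH2 bridges at once.
- Macrocycle ⇐ intramolecular alkylation of the ring A 2-lithio-1,3-dithiane (masked acyl anion of an aldehyde carbon) by the ring D benzylic chloride; this makes the A–CH2–CH2–D bond.
- Seco chain ⇐ Cu-catalysed A–O–B ether coupling ⇐ ring C lithio-dithiane + 4-bromobenzyl bromide (B–CH2–CH2–C bond, same reversed polarity).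
- C–O–D ether ⇐ SNAr of o-vanillin dithiane on 2-fluorobenzaldehyde. Starting materials: o-vanillin, 2-fluorobenzaldehyde, 4-bromobenzyl bromide, 3-hydroxy-4,5-dimethoxybenzaldehyde.

Assumption: the target has no stereocentre and its macrocycle conformers are taken to interconvert freely, so it is treated as achiral and no step needs enantiocontrol.

**Route**

Step 1
Reactants: 1 o-vanillin (2-hydroxy-3-methoxybenzaldehyde)
Product: 2 2-(1,3-dithian-2-yl)-6-methoxyphenol
Conditions: HS(CH2)3SH (1.1 equiv), BF3·OEt2 (0.2 equiv), CH2Cl2, 0 °C → rt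
Reagents that add atoms: 1,3-propanedithiol, SCCCS
Why: Lewis-acid-catalysed dithioacetalisation converts the aldehyde into the 1,3-dithiane that later serves as the acyl anion equivalent; the free phenol is untouched and no stereocentre is formed.

Step 2
Reactants: 2 2-(1,3-dithian-2-yl)-6-methoxyphenol; 3 2-fluorobenzaldehyde
Product: 5 {2-[2-(1,3-dithian-2-yl)-6-methoxyphenoxy]phenyl}methanol, via ether aldehyde 4 (not isolated)
Conditions: K2CO3 (2 equiv), DMF, 110 °C, Ar; then 0 °C, MeOH, NaBH4
Reagents that add atoms: none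
Why: Nucleophilic aromatic substitution (SNAr) of the phenoxide on the fluoride activated by the ortho-formyl group, then borohydride reduction in the same flask so that no carbonyl is left to intercept the carbanion of step 3; no stereocentre is formed.

Step 3
Reactants: 5 {2-[2-(1,3-dithian-2-yl)-6-methoxyphenoxy]phenyl}methanol; 6 1-bromo-4-(bromomethyl)benzene
Product: 8 (2-{2-[2-(4-bromobenzyl)-1,3-dithian-2-yl]-6-methoxyphenoxy}phenyl)methanol, via dilithio dianion 7 (not isolated)
Conditions: n-BuLi (2.05 equiv), THF, −78 → −25 °C; then 6, −78 → −40 °C; H2O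
Reagents that add atoms: n-butyllithium, [Li]CCCC (its lithium is carried only by intermediate 7)
Why: Corey–Seebach alkylation: the 2-lithio-2-aryl-1,3-dithiane (masked acyl anion of the former aldehyde carbon) displaces the benzylic bromide far faster than the lithium alkoxide does and leaves the aryl bromide alone, joining two natively electrophilic carbons; the new quaternary carbon is not a stereocentre.

Step 4
Reactants: 9 3-hydroxy-4,5-dimethoxybenzaldehyde
Product: 10 5-(1,3-dithian-2-yl)-2,3-dimethoxyphenol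
Conditions: HS(CH2)3SH (1.1 equiv), BF3·OEt2 (0.2 equiv), CH2Cl2, 0 °C → rt
Reagents that add atoms: 1,3-propanedithiol, SCCCS
Why: The same Lewis-acid-catalysed dithioacetalisation installs the second acyl anion precursor on ring A; no stereocentre is formed.

Step 5
Reactants: 8 (2-{2-[2-(4-bromobenzyl)-1,3-dithian-2-yl]-6-methoxyphenoxy}phenyl)methanol; 10 5-(1,3-dithian-2-yl)-2,3-dimethoxyphenol
Product: 11 {2-[2-(2-{4-[5-(1,3-dithian-2-yl)-2,3-dimethoxyphenoxy]benzyl}-1,3-dithian-2-yl)-6-methoxyphenoxy]phenyl}methanol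
Conditions: CuI (10 mol %), picolinic acid (20 mol %), K3PO4 (2 equiv), DMSO, 90 °C, Ar
Reagents that add atoms: none
Why: Ullmann-type Cu-catalysed C–O coupling arylates the phenoxide of 10 selectively over the primary alcohol of 8, and K3PO4 is far too weak to touch the dithiane C–H; no stereocentre is formed.

Step 6
Reactants: 11 {2-[2-(2-{4-[5-(1,3-dithian-2-yl)-2,3-dimethoxyphenoxy]benzyl}-1,3-dithian-2-yl)-6-methoxyphenoxy]phenyl}methanol
Product: 13 2-(3-{4-[(2-{2-[2-(chloromethyl)phenoxy]-3-methoxyphenyl}-1,3-dithian-2-yl)methyl]phenoxy}-4,5-dimethoxyphenyl)-1,3-dithiane, via benzylic mesylate 12 (not isolated)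
Conditions: MsCl (1.3 equiv), Et3N (1.5 equiv), LiCl (5 equiv), THF, 0 °C → rt
Reagents that add atoms: methanesulfonyl chloride, CS(=O)(=O)Cl (mesyl group in intermediate 12 only); lithium chloride, [Li+].[Cl-] (chlorine of 13)
Why: Mesylation of the primary benzylic alcohol followed by SN2 displacement with chloride in the same flask; a chloride is chosen because it tolerates the amide base of step 7 better than a bromide or sulfonate.

Step 7
Reactants: 13 2-(3-{4-[(2-{2-[2-(chloromethyl)phenoxy]-3-methoxyphenyl}-1,3-dithian-2-yl)methyl]phenoxy}-4,5-dimethoxyphenyl)-1,3-dithiane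
Product: 15 macrocyclic bis(1,3-dithiane) (tri-O-methyl target with a spiro-1,3-dithiane on the benzylic carbon next to ring A and on the benzylic carbon next to ring C), via lithiated dithiane 14 (not isolated)
Conditions: LiN(i-Pr)2 (1.3 equiv), THF–DMPU (10:1), 2 mM, −78 °C (30 min) → 0 °C (4 h)
Reagents that add atoms: lithium diisopropylamide, CC(C)N([Li])C(C)C (its lithium is carried only by intermediate 14)
Why: Proposed new method: the hindered amide removes the 2-aryl-1,3-dithiane C–H (pKa about 31) much faster than it attacks the benzylic chloride, and the sulfur-stabilised acyl anion equivalent then closes the 17-membered ring by SN2 at high dilution, joining the former aldehyde carbon to a benzylic halide carbon (both natively electrophilic) with no stereocentre formed; closest known reaction types are the intramolecular Corey–Seebach alkylation of ω-halo dithianes and the macrocyclising alkylation of protected cyanohydrin anions.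

Step 8
Reactants: 15 macrocyclic bis(1,3-dithiane)
Product: 16 tri-O-methyl target (the three phenolic OH as OMe)
Conditions: Raney Ni (W-2, large excess), EtOH–THF, reflux
Reagents that add atoms: none
Why: Raney Ni hydrogenolysis of the C–S bonds (Mozingo-type desulfurisation) turns both dithioketal carbons into CH2 and so delivers both CH2–CH2 bridges in one operation; aryl ethers are inert.

Step 9
Reactants: 16 tri-O-methyl target
Product: 17 CNP0290892.0 (target)
Conditions: BBr3 (6 equiv), CH2Cl2, −78 °C → rt; then H2O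
Reagents that add atoms: none
Why: BBr3 O-demethylation cleaves the three aryl methyl ethers while diaryl ethers resist; the product has no stereocentre.

**Compound list**

1 | o-vanillin (2-hydroxy-3-methoxybenzaldehyde) | COc1cccc(C=O)c1O | starting material
2 | 2-(1,3-dithian-2-yl)-6-methoxyphenol | COc1cccc(C2SCCCS2)c1O | intermediate
3 | 2-fluorobenzaldehyde | O=Cc1ccccc1F | starting material
4 | 2-[2-(1,3-dithian-2-yl)-6-methoxyphenoxy]benzaldehyde (not isolated) | COc1cccc(C2SCCCS2)c1Oc1ccccc1C=O | intermediate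
5 | {2-[2-(1,3-dithian-2-yl)-6-methoxyphenoxy]phenyl}methanol | COc1cccc(C2SCCCS2)c1Oc1ccccc1CO | intermediate
6 | 1-bromo-4-(bromomethyl)benzene (4-bromobenzyl bromide) | BrCc1ccc(Br)cc1 | starting material
7 | dilithio dianion of 5 (lithium alkoxide, 2-lithio-1,3-dithiane; not isolated) | COc1cccc(C2([Li])SCCCS2)c1Oc1ccccc1CO[Li] | intermediate
8 | (2-{2-[2-(4-bromobenzyl)-1,3-dithian-2-yl]-6-methoxyphenoxy}phenyl)methanol | COc1cccc(C2(Cc3ccc(Br)cc3)SCCCS2)c1Oc1ccccc1CO | intermediate
9 | 3-hydroxy-4,5-dimethoxybenzaldehyde | COc1cc(C=O)cc(O)c1OC | starting material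
10 | 5-(1,3-dithian-2-yl)-2,3-dimethoxyphenol | COc1cc(C2SCCCS2)cc(O)c1OC | intermediate
11 | {2-[2-(2-{4-[5-(1,3-dithian-2-yl)-2,3-dimethoxyphenoxy]benzyl}-1,3-dithian-2-yl)-6-methoxyphenoxy]phenyl}methanol | COc1cc(C2SCCCS2)cc(Oc2ccc(CC3(c4cccc(OC)c4Oc4ccccc4CO)SCCCS3)cc2)c1OC | intermediate
12 | methanesulfonate of 11 (not isolated) | COc1cc(C2SCCCS2)cc(Oc2ccc(CC3(c4cccc(OC)c4Oc4ccccc4COS(C)(=O)=O)SCCCS3)cc2)c1OC | intermediate
13 | 2-(3-{4-[(2-{2-[2-(chloromethyl)phenoxy]-3-methoxyphenyl}-1,3-dithian-2-yl)methyl]phenoxy}-4,5-dimethoxyphenyl)-1,3-dithiane | COc1cc(C2SCCCS2)cc(Oc2ccc(CC3(c4cccc(OC)c4Oc4ccccc4CCl)SCCCS3)cc2)c1OC | intermediate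
14 | 2-lithio-1,3-dithiane derived from 13 (lithium on the ring A dithiane carbon; not isolated) | COc1cc(C2([Li])SCCCS2)cc(Oc2ccc(CC3(c4cccc(OC)c4Oc4ccccc4CCl)SCCCS3)cc2)c1OC | intermediate
15 | macrocyclic bis(1,3-dithiane): tri-O-methyl target with spiro-1,3-dithianes on the benzylic carbons next to ring A and ring C (17-membered ring, no stereocentre) | COc1cc2cc(c1OC)Oc1ccc(cc1)CC1(SCCCS1)c1cccc(OC)c1Oc1ccccc1CC23SCCCS3 | intermediate
16 | tri-O-methyl target | COc1cc2cc(c1OC)Oc1ccc(cc1)CCc1cccc(OC)c1Oc1ccccc1CC2 | intermediate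
17 | CNP0290892.0 | Oc1cc2cc(c1O)Oc1ccc(cc1)CCc1cccc(O)c1Oc1ccccc1CC2 | target

**Step count and risks**

Total steps: 9. Longest linear sequence: 8 (steps 1, 2, 3, 5, 6, 7, 8, 9; step 4 is the side branch).

Steps most likely to fail:

Step 7 (macrocyclising dithiane alkylation; risks are attack of the base on the benzylic chloride and oligomerisation). Fallback: close the ring by an intramolecular Wittig olefination instead. It sets out from 11. MeI and CaCO3 in aqueous MeCN at 50 °C remove both dithianes and give the keto-aldehyde alcohol 3-{4-[2-(2-{2-(hydroxymethyl)phenoxy}-3-methoxyphenyl)-2-oxoethyl]phenoxy}-4,5-dimethoxybenzaldehyde F1. PPh3·HBr in MeCN at reflux converts its benzylic alcohol into {2-[2-(2-{4-[5-formyl-2,3-dimethoxyphenoxy]phenyl}acetyl)-6-methoxyphenoxy]benzyl}triphenylphosphonium bromide F2. NaOMe in CH2Cl2 at high dilution gives the macrocyclic stilbene ketone (tri-O-methyl macrocycle with CH=CH between rings D and A and C=O next to ring C, E/Z mixture) F3. H2 over Pd/C in AcOH with catalytic HClO4 saturates the alkene and hydrogenolyses the aryl ketone to CH2, which comes back to the route at 16.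

Step 5 (Cu-catalysed ether coupling in the presence of two dithianes, which may bind copper). Fallback: make the A–O–B ether by SNAr before the C–C bond instead of by copper catalysis after it. It sets out from 10. K2CO3 in DMF at 120 °C with 4-fluorobenzaldehyde gives 4-[5-(1,3-dithian-2-yl)-2,3-dimethoxyphenoxy]benzaldehyde F4, which NaBH4 reduces in the same flask to {4-[5-(1,3-dithian-2-yl)-2,3-dimethoxyphenoxy]phenyl}methanol F5. PBr3 in CH2Cl2 at 0 °C gives 2-{3-[4-(bromomethyl)phenoxy]-4,5-dimethoxyphenyl}-1,3-dithiane F6. This bromide alkylates dilithio dianion 7 (made from 5 as in step 3) at −78 °C and comes back to the route at 11.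

Step 2 (SNAr of a phenol flanked by two ortho substituents). Fallback: a carboxylate-assisted Ullmann condensation. It sets out from 2, which is heated with 2-bromobenzoic acid, Cu powder (10 mol %) and K2CO3 in DMF at 130 °C to give 2-[2-(1,3-dithian-2-yl)-6-methoxyphenoxy]benzoic acid F7. LiAlH4 in THF reduces the acid and comes back to the route at 5.

**Further compounds**

F1 | step 7 | 3-{4-[2-(2-{2-(hydroxymethyl)phenoxy}-3-methoxyphenyl)-2-oxoethyl]phenoxy}-4,5-dimethoxybenzaldehyde | COc1cc(C=O)cc(Oc2ccc(CC(=O)c3cccc(OC)c3Oc3ccccc3CO)cc2)c1OC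
F2 | step 7 | {2-[2-(2-{4-[5-formyl-2,3-dimethoxyphenoxy]phenyl}acetyl)-6-methoxyphenoxy]benzyl}triphenylphosphonium bromide | COc1cc(C=O)cc(Oc2ccc(CC(=O)c3cccc(OC)c3Oc3ccccc3C[P+](c3ccccc3)(c3ccccc3)c3ccccc3)cc2)c1OC.[Br-]
F3 | step 7 | macrocyclic stilbene ketone (tri-O-methyl macrocycle with CH=CH between rings D and A and C=O next to ring C, E/Z mixture) | COc1cc2cc(c1OC)Oc1ccc(cc1)CC(=O)c1cccc(OC)c1Oc1ccccc1C=C2
F4 | step 5 | 4-[5-(1,3-dithian-2-yl)-2,3-dimethoxyphenoxy]benzaldehyde | COc1cc(C2SCCCS2)cc(Oc2ccc(C=O)cc2)c1OC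
F5 | step 5 | {4-[5-(1,3-dithian-2-yl)-2,3-dimethoxyphenoxy]phenyl}methanol | COc1cc(C2SCCCS2)cc(Oc2ccc(CO)cc2)c1OC
F6 | step 5 | 2-{3-[4-(bromomethyl)phenoxy]-4,5-dimethoxyphenyl}-1,3-dithiane | COc1cc(C2SCCCS2)cc(Oc2ccc(CBr)cc2)c1OC
F7 | step 2 | 2-[2-(1,3-dithian-2-yl)-6-methoxyphenoxy]benzoic acid | COc1cccc(C2SCCCS2)c1Oc1ccccc1C(=O)O
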